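The earlier runs and the new flask were generated by integration for substances that don't exist; the scatter is artificial.

Take 42.1% of the first end groups charged as the number to carry: this is the links ceiling, what the charges leave as links if each first end group, second end group and protic impurity reacts.

| flask | first end groups | second end groups | protic impurity | remark | time |
|---|---|---|---|---|---|
| Wednesday's | 0.48 M | 0.47 M | 0.144 M | run made earlier |  |
| Sunday's | 0.48 M | 0.47 M | 0.29 M | run made earlier |  |
| alder | 0.48 M | 0.470 M (fed, over 15 h) | 0.144 M | all else is in the flask from the start; the feed brings no volume worth counting | 25 h |
| birch | 0.48 M (fed, over 15 h) | 0.470 M | 0.144 M | all else is in the flask from the start; the feed brings no volume worth counting | 25 h |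
| ash | 0.48 M (fed, over 4.0 h) | 0.470 M | 0.144 M | all else is in the flask from the start; the feed brings no volume worth counting | 25 h |
| maple | 0.48 M | 0.470 M | 0.144 M | everything together at the start | 25 h |
| oak | 0.48 M | 0.470 M (in portions, 4, over 15 h) | 0.144 M | first portion at the start, last at 15 h | 25 h |

| Wednesday's: time / h | Wednesday's: links / % | Sunday's: time / h | Sunday's: links / % |
|---|---|---|---|
| 1.33 | 40.1 | 0.417 | 23.8 |
| 2.00 | 42.0 | 0.667 | 30.3 |
| 3.00 | 41.0 | 1.00 | 32.7 |
| 5.00 | 39.8 | 2.00 | 35.0 |
| 10.0 | 38.1 | 3.00 | 33.1 |
| 15.0 | 36.9 | 5.00 | 28.5 |

(readings scatter by 0.5 percentage points)

- the best flask by amount of links, in percent of the first end groups charged; "all alike" if 1.5 percentage points covers them all (alder / birch / ash / maple / oak / all alike)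
- amount of links at the end, in percent of the first end groups charged, alder
- amount of links at the end, in percent of the first end groups charged, birch
- amount of links at the end, in percent of the first end groups charged, ash
- amount of links at the end, in percent of the first end groups charged, maple
- amount of links at the end, in percent of the first end groups charged, oak

- candidate steps: first end groups + second end groups -> links + by-product; first end groups + protic impurity -> quenched substrate; second end groups + links -> over-reaction product

Build the ceiling one step at a time, in fractions of the first end groups charged. With the main step alone, second end groups are the smaller charge, the limiting reagent, so links reach 97.9%. Add the quench: protic impurity takes 30.0% one for one, so 70.0% remain to couple, links drop to that figure, and second end groups stand over by 27.9%. Add over-reaction: each of those destroys one link, so subtract the excess and arrive at 42.1%.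

For these charges the rule follows: links equal the ceiling minus twice the first end groups that stay unreacted after second end groups and protic impurity have reacted to the last. Count the forms: first end groups stand as links, over-reaction product, quenched substrate or unreacted, and each link holds one second end group, each over-reaction product two. So by this rule the feeds share maple's ceiling, and whatever they lose must show as first end groups left over.

Sunday's charges give −18.7%, below zero, and its links do fall harder, by 6.5 percentage points from 2.00 h to 5.00 h, against 2.2 points on Wednesday's over the same hours.

Maple repeats Wednesday's charges, so replace its tail by a mean slope. The readings fell 1.7 points from 5.00 h to 10.0 h, then 1.2 points from there to 15.0 h. Hold the later fall for the two like spans left and the estimate for maple comes to 34.5%. But the readings fall less in the later span than in the earlier one, so take the middle between that estimate and the last reading: my figure is 35.7%, give or take 1.2 points.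

The forecast, made from these runs, puts maple first: alder 27%, birch 22%, ash 32%, oak 29%, and maple 35.9%, between 34.5% and 37%, a little above mine. Its ground: “Maple repeats Wednesday, so extending its slow tail gives about 36%”.

The flasks give alder 31.3%, birch 23.0%, ash 32.4%, oak 31.6% and maple 36.3%, so maple stands highest, and the forecast held.

    first end groups + second end groups → links + by-product (k = 2.20 M⁻¹ h⁻¹)
    first end groups + protic impurity → quenched substrate (k = 2.90 M⁻¹ h⁻¹)
    second end groups + links → over-reaction product (k = 1.00 M⁻¹ h⁻¹)

In maple, links have a half-life of 1.5 h by over-reaction alone with the other concentrations as charged, short against the 25 h of the run. Yet at 0.559 h links are still made 3.92 times faster than used up. At 250 h maple has second end groups at 0% and protic impurity at 0%, with 2.90% first end groups left, and the ceiling less twice that is 36.3%, against 36.3% found. Birch at 250 h holds 9.55%, which gives 23.0%, against 23.0% found.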